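**Plan**

- Retrosynthesis (tricyclic intermediates carry furo[2,3-h]chromene locants: chroman O-1 to C-6, C-6a, furan O-7, C-8, C-9, quaternary C-9a, C-9b). Cut first the bond between the aryl ketone carbon and the carbinol C-9 of the 3-hydroxychroman-4-one ring, giving keto aldehyde 26. Then cut the aryl O–C-9a bond (phenol dearomatisation, the aryloxy unit delivered from O-9 through a temporary benzyl ether ring). Then cut the furanone C-9–C-9a and O-7–C-8 bonds, and last the chroman O-1–C-2 and C-3–C-4 (aldol) bonds.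
- Forward order of rings: chroman (steps 1–5), furanone on its C-7/C-8 edge (6–9), seven-membered tether ring formed together with the cyclohexadienone (14–16), tether opened (17, 18), chromanone ring last (19).
- Feature that makes the key event possible: in 26 the formyl carbon sits on the aryl ring that is bound through oxygen to C-9a, next to the furanone ketone C-9. Its acyl-anion form can therefore reach C-9 in a six-membered array, and only on the face of the aryloxy group. C-8–H, flanked by that ketone, O-7 and the anisyl ring, is acidic, so the two C-8 epimers interconvert.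
- Stereochemistry: C-2 comes from asymmetric transfer hydrogenation and Mitsunobu inversion. The C-9 alcohol from a dynamic transfer hydrogenation is relayed by the tether to C-9a. C-9a then dictates the new carbinol C-9, and C-8 is funnelled to one epimer in the key step.

Key step: step 19

Remark: allyl means prop-2-enyl; methyl 2-bromo-2-(4-methoxyphenyl)acetate (11) is taken as a purchasable racemate; compounds 8–14 carry chromane locants.

**Step 1**
Reactants: 1 2,4,6-trihydroxybenzaldehyde
Product: 2 2,6-dihydroxy-4-(methoxymethoxy)benzaldehyde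
Conditions: MOMCl (1.0 equiv), i-Pr2NEt, CH2Cl2, 0 °C
Reagents that add atoms: chloromethyl methyl ether, COCCl
Why: Williamson-type O-alkylation; the 4-OH is para to the formyl group, not chelated and the most acidic, so one equivalent of reagent should alkylate it first.

**Step 2**
Reactants: 2 2,6-dihydroxy-4-(methoxymethoxy)benzaldehyde
Product: 3 2-(allyloxy)-6-hydroxy-4-(methoxymethoxy)benzaldehyde
Conditions: allyl bromide (1.0 equiv), K2CO3, acetone, 40 °C
Reagents that add atoms: allyl bromide, C=CCBr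
Why: Williamson mono-allylation of one of two equivalent phenols; the remaining OH stays hydrogen-bonded to the aldehyde and should react much more slowly.

**Step 3**
Reactants: 3 2-(allyloxy)-6-hydroxy-4-(methoxymethoxy)benzaldehyde; 4 1-(4-methoxyphenyl)ethanone
Product: 5 (E)-3-[2-(allyloxy)-6-hydroxy-4-(methoxymethoxy)phenyl]-1-(4-methoxyphenyl)prop-2-en-1-one
Conditions: KOH, EtOH/H2O, 40 °C
Reagents that add atoms: none
Why: Claisen–Schmidt aldol condensation of the acetophenone enolate with the aldehyde, E1cB loss of water giving the conjugated E-enone.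

**Step 4**
Reactants: 5 (E)-3-[2-(allyloxy)-6-hydroxy-4-(methoxymethoxy)phenyl]-1-(4-methoxyphenyl)prop-2-en-1-one
Product: 7 3-(allyloxy)-2-[(3R)-3-hydroxy-3-(4-methoxyphenyl)propyl]-5-(methoxymethoxy)phenol, via saturated ketone 6 (not isolated)
Conditions: RuCl[(R,R)-TsDPEN](p-cymene) (2 mol %), HCO2Na, H2O/DMF, 40 °C
Reagents that add atoms: none
Why: Noyori–Ikariya transfer hydrogenation; the Ru–H should first reduce the conjugated C=C (as known for chalcones) and then the aryl ketone, the (R,R)-ligand setting the (R)-carbinol as with acetophenones, while the allyl ether is inert.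

**Step 5**
Reactants: 7 3-(allyloxy)-2-[(3R)-3-hydroxy-3-(4-methoxyphenyl)propyl]-5-(methoxymethoxy)phenol
Product: 8 (2S)-5-(allyloxy)-7-(methoxymethoxy)-2-(4-methoxyphenyl)chromane
Conditions: PPh3, DIAD, THF, 0 °C
Reagents that add atoms: none
Why: intramolecular Mitsunobu etherification; the phenol displaces the activated benzylic alcohol in a six-membered SN2 closure with inversion, which should give the (2S)-chroman.

**Step 6**
Reactants: 8 (2S)-5-(allyloxy)-7-(methoxymethoxy)-2-(4-methoxyphenyl)chromane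
Product: 9 (2S)-5-(allyloxy)-8-bromo-7-(methoxymethoxy)-2-(4-methoxyphenyl)chromane
Conditions: NBS (1.0 equiv), CH2Cl2, −40 °C
Reagents that add atoms: N-bromosuccinimide, O=C1CCC(=O)N1Br
Why: electrophilic aromatic bromination; C-8 (between O-1 and the 7-alkoxy group, para to the 5-alkoxy group) is the most nucleophilic position of 5,7-dialkoxychromans, as in catechin ethers.

**Step 7**
Reactants: 9 (2S)-5-(allyloxy)-8-bromo-7-(methoxymethoxy)-2-(4-methoxyphenyl)chromane
Product: 10 (2S)-5-(allyloxy)-8-bromo-2-(4-methoxyphenyl)chroman-7-ol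
Conditions: HCl (0.2 M), MeOH, 40 °C
Reagents that add atoms: none
Why: acid-catalysed acetal exchange removes the MOM group; the allyl ether, the aryl bromide and the far less basic chroman ether should survive dilute acid.

**Step 8**
Reactants: 10 (2S)-5-(allyloxy)-8-bromo-2-(4-methoxyphenyl)chroman-7-ol; 11 methyl 2-bromo-2-(4-methoxyphenyl)acetate
Product: 13 2-{[(2S)-5-(allyloxy)-8-bromo-2-(4-methoxyphenyl)chroman-7-yl]oxy}-2-(4-methoxyphenyl)acetic acid (both epimers at the acetic acid carbon), via methyl ester 12 (not isolated)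
Conditions: K2CO3, DMF, 25 °C; then LiOH, THF/H2O, 25 °C; HCl (aq.) to pH 3
Reagents that add atoms: lithium hydroxide, [Li+].[OH-]
Why: Williamson O-alkylation of the phenoxide with the activated benzylic α-bromo ester, then saponification; the new stereocenter forms without control, which does not matter because it is epimerised later.

**Step 9**
Reactants: 13 2-{[(2S)-5-(allyloxy)-8-bromo-2-(4-methoxyphenyl)chroman-7-yl]oxy}-2-(4-methoxyphenyl)acetic acid
Product: 15 (2S)-5-(allyloxy)-2,8-bis(4-methoxyphenyl)-3,4-dihydro-2H-furo[2,3-h]chromen-9(8H)-one (both C-8 epimers), via aryllithium carboxylate 14 (not isolated)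
Conditions: n-BuLi (2.2 equiv), THF, −78 → 0 °C; NH4Cl (aq.)
Reagents that add atoms: none
Why: Parham cyclisation; the first equivalent forms the carboxylate, the second exchanges Br for Li, and the aryllithium adds in a five-membered closure to the lithium carboxylate, whose dianionic adduct cannot add twice and should collapse to the ketone on work-up.

**Step 10**
Reactants: 15 (2S)-5-(allyloxy)-2,8-bis(4-methoxyphenyl)-3,4-dihydro-2H-furo[2,3-h]chromen-9(8H)-one
Product: 16 (2S,8R,9R)-5-(allyloxy)-2,8-bis(4-methoxyphenyl)-3,4,8,9-tetrahydro-2H-furo[2,3-h]chromen-9-ol (8,9-cis)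
Conditions: RuCl[(S,S)-TsDPEN](p-cymene) (2 mol %), HCO2Na, H2O/DMF, 40 °C, argon
Reagents that add atoms: none
Why: asymmetric transfer hydrogenation with dynamic kinetic resolution; C-8–H (α-aryl, α-aryloxy) epimerises fast, hydride is delivered anti to the 8-aryl group (cis alcohol) and the (S,S)-ligand should select the 9R carbinol, as for 2-substituted indanones and chromanones.

**Step 11**
Reactants: 17 2-hydroxy-4,6-dimethoxybenzaldehyde
Product: 18 2-(allyloxy)-4,6-dimethoxybenzaldehyde
Conditions: allyl bromide, K2CO3, DMF, 50 °C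
Reagents that add atoms: allyl bromide, C=CCBr
Why: Williamson allylation of the only phenol.

**Step 12**
Reactants: 18 2-(allyloxy)-4,6-dimethoxybenzaldehyde
Product: 19 [2-(allyloxy)-4,6-dimethoxyphenyl]methanol
Conditions: NaBH4, MeOH, 0 °C
Reagents that add atoms: none
Why: borohydride reduction of the aldehyde; the allyl ether is not touched.

**Step 13**
Reactants: 19 [2-(allyloxy)-4,6-dimethoxyphenyl]methanol
Product: 21 1-(allyloxy)-2-(chloromethyl)-3,5-dimethoxybenzene, via benzylic mesylate 20 (not isolated)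
Conditions: MsCl, Et3N, CH2Cl2, −20 → 0 °C; used at once without purification
Reagents that add atoms: methanesulfonyl chloride, CS(=O)(=O)Cl
Why: the mesylate of this 2,4,6-trioxygenated benzyl alcohol is displaced in the flask by chloride (SN1-like), the usual outcome for electron-rich benzylic alcohols.

**Step 14**
Reactants: 16 (2S,8R,9R)-5-(allyloxy)-2,8-bis(4-methoxyphenyl)-3,4,8,9-tetrahydro-2H-furo[2,3-h]chromen-9-ol; 21 1-(allyloxy)-2-(chloromethyl)-3,5-dimethoxybenzene
Product: 22 (2S,8R,9R)-5-(allyloxy)-9-{[2-(allyloxy)-4,6-dimethoxybenzyl]oxy}-2,8-bis(4-methoxyphenyl)-3,4,8,9-tetrahydro-2H-furo[2,3-h]chromene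
Conditions: NaH, n-Bu4NI (cat.), THF/DMF, 0 °C
Reagents that add atoms: none
Why: Williamson etherification of the secondary alkoxide with the very reactive benzylic chloride under basic conditions; the C-9–O bond is not broken, so the 9R configuration is kept.

**Step 15**
Reactants: 22 (2S,8R,9R)-5-(allyloxy)-9-{[2-(allyloxy)-4,6-dimethoxybenzyl]oxy}-2,8-bis(4-methoxyphenyl)-3,4,8,9-tetrahydro-2H-furo[2,3-h]chromene
Product: 23 (2S,8R,9R)-9-[(2-hydroxy-4,6-dimethoxybenzyl)oxy]-2,8-bis(4-methoxyphenyl)-3,4,8,9-tetrahydro-2H-furo[2,3-h]chromen-5-ol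
Conditions: Pd(PPh3)4 (5 mol %), morpholine, THF, 25 °C
Reagents that add atoms: none
Why: Tsuji–Trost deallylation; zerovalent palladium ionises both aryl allyl ethers and morpholine traps the allyl unit, while benzyl ethers do not ionise under these neutral to basic conditions.

**Step 16**
Reactants: 23 (2S,8R,9R)-9-[(2-hydroxy-4,6-dimethoxybenzyl)oxy]-2,8-bis(4-methoxyphenyl)-3,4,8,9-tetrahydro-2H-furo[2,3-h]chromen-5-ol
Product: 24 (2S,8R,9S,9aS)-2,8-bis(4-methoxyphenyl)-3,4,8,9-tetrahydro-2H-furo[2,3-h]chromen-5(9aH)-one whose O-9 and C-9a are bridged by a 3,5-dimethoxy-1,2-phenylene-methylene unit (CH2 on O-9, aryl oxygen on C-9a; 1,4-dioxepine ring cis-fused at C-9/C-9a)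
Conditions: PhI(OAc)2 (1.05 equiv), CF3CH2OH/CH2Cl2, −40 → −10 °C
Reagents that add atoms: none
Why: hypervalent-iodine oxidative dearomatisation (the phenol–phenol C–O coupling type known from griseofulvin-like spiro ethers); the more electron-rich, para-substituted chroman phenol is activated at oxygen and the tethered phenol attacks the para carbon C-9a in a seven-membered closure that is only possible on the face of O-9, which should set 9aS by relay from C-9.

**Step 17**
Reactants: 24 the tethered dienone described in step 16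
Product: 25 2-{[(2S,8R,9S,9aS)-9-hydroxy-2,8-bis(4-methoxyphenyl)-5-oxo-3,4,8,9-tetrahydro-2H-furo[2,3-h]chromen-9a(5H)-yl]oxy}-4,6-dimethoxybenzaldehyde
Conditions: DDQ (1.1 equiv), CH2Cl2/pH 7 phosphate buffer, 0 °C
Reagents that add atoms: water, O
Why: oxidative benzyl ether cleavage; DDQ abstracts hydride from the 2,4,6-trioxygenated benzylic CH2 (far more electron-rich than the two anisyl methines, compare dimethoxybenzyl with PMB ethers), water adds to the oxocarbenium ion and the hemiacetal collapses to the aldehyde and the C-9 alcohol.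

**Step 18**
Reactants: 25 2-{[(2S,8R,9S,9aS)-9-hydroxy-2,8-bis(4-methoxyphenyl)-5-oxo-3,4,8,9-tetrahydro-2H-furo[2,3-h]chromen-9a(5H)-yl]oxy}-4,6-dimethoxybenzaldehyde
Product: 26 2-{[(2S,8R,9aS)-2,8-bis(4-methoxyphenyl)-5,9-dioxo-3,4,8,9-tetrahydro-2H-furo[2,3-h]chromen-9a(5H)-yl]oxy}-4,6-dimethoxybenzaldehyde (expected as the 8R epimer; any 8S epimer is carried along)
Conditions: Dess–Martin periodinane (1.3 equiv), CH2Cl2, 0 → 25 °C
Reagents that add atoms: none
Why: Dess–Martin oxidation of the secondary alcohol to the furanone ketone under non-basic conditions; the hindered aryl aldehyde is not oxidised and a seven-membered lactol is not favoured.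

**Step 19**
Reactants: 26 2-{[(2S,8R,9aS)-2,8-bis(4-methoxyphenyl)-5,9-dioxo-3,4,8,9-tetrahydro-2H-furo[2,3-h]chromen-9a(5H)-yl]oxy}-4,6-dimethoxybenzaldehyde
Product: 28 CNP0251458.2, the (2S,8S,9R,9aS) pentacycle in which the former formyl carbon is the C-4 ketone of a 5,7-dimethoxy-3-hydroxychroman-4-one whose C-3 is C-9 and whose C-2 is C-9a, via C-8 epimer 27 (not isolated)
Conditions: 2-(pentafluorophenyl)-6,7-dihydro-5H-pyrrolo[2,1-c][1,2,4]triazol-2-ium tetrafluoroborate (20 mol %), i-Pr2NEt (30 mol %), toluene, 25 → 40 °C, argon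
Reagents that add atoms: none
Why: The free carbene from the triazolium salt adds to the formyl group, proton transfer gives the Breslow intermediate, this acyl-anion equivalent adds to the furanone ketone C-9, and proton transfer with loss of the carbene releases the α-hydroxy ketone. The closest known reaction type is the NHC-catalysed intramolecular crossed aldehyde–ketone benzoin reaction that gives 3-hydroxychroman-4-ones, including its dynamic variants with ketones that epimerise at the α-carbon. The one ring closed is the chromanone ring, by a 6-exo-trig attack on the C-9 carbonyl. The new carbinol C-9 is controlled by C-9a, because the aryl–O–C-9a tether lets the nucleophile reach only the ketone face syn to the aryloxy group (cis ring fusion, 9R); C-8 is set by base-mediated epimerisation of 26 to 27 through the C-8 enolate and by faster closure of the epimer whose anisyl group is anti to the incoming acyl carbon (8S), so both epimers should converge on one product. The step needs benzoin addition to win over Stetter addition to the dienone, over loss of the aryloxide from the C-8 enolate and over retro-aldol opening of the product: both dienone β-carbons carry oxygen and are fully substituted (poor, hindered acceptors), C-9 is a strained, inductively activated ketone held in a six-membered array, and a small N-C6F5 carbene with only a weak amine base keeps enolate and alkoxide concentrations low.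

**Compound list**

1 | 2,4,6-trihydroxybenzaldehyde | O=Cc1c(O)cc(O)cc1O | starting material
2 | 2,6-dihydroxy-4-(methoxymethoxy)benzaldehyde | O=Cc1c(O)cc(OCOC)cc1O | intermediate
3 | 2-(allyloxy)-6-hydroxy-4-(methoxymethoxy)benzaldehyde | O=Cc1c(O)cc(OCOC)cc1OCC=C | intermediate
4 | 1-(4-methoxyphenyl)ethanone | CC(=O)c1ccc(OC)cc1 | starting material
5 | (E)-3-[2-(allyloxy)-6-hydroxy-4-(methoxymethoxy)phenyl]-1-(4-methoxyphenyl)prop-2-en-1-one | COc1ccc(cc1)C(=O)/C=C/c1c(O)cc(OCOC)cc1OCC=C | intermediate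
6 | 3-[2-(allyloxy)-6-hydroxy-4-(methoxymethoxy)phenyl]-1-(4-methoxyphenyl)propan-1-one | COc1ccc(cc1)C(=O)CCc1c(O)cc(OCOC)cc1OCC=C | intermediate
7 | 3-(allyloxy)-2-[(3R)-3-hydroxy-3-(4-methoxyphenyl)propyl]-5-(methoxymethoxy)phenol | COc1ccc(cc1)[C@H](O)CCc1c(O)cc(OCOC)cc1OCC=C | intermediate
8 | (2S)-5-(allyloxy)-7-(methoxymethoxy)-2-(4-methoxyphenyl)chromane | COc1ccc([C@@H]2CCc3c(OCC=C)cc(OCOC)cc3O2)cc1 | intermediate
9 | (2S)-5-(allyloxy)-8-bromo-7-(methoxymethoxy)-2-(4-methoxyphenyl)chromane | COc1ccc([C@@H]2CCc3c(OCC=C)cc(OCOC)c(Br)c3O2)cc1 | intermediate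
10 | (2S)-5-(allyloxy)-8-bromo-2-(4-methoxyphenyl)chroman-7-ol | COc1ccc([C@@H]2CCc3c(OCC=C)cc(O)c(Br)c3O2)cc1 | intermediate
11 | methyl 2-bromo-2-(4-methoxyphenyl)acetate (racemate) | COC(=O)C(Br)c1ccc(OC)cc1 | starting material
12 | methyl 2-{[(2S)-5-(allyloxy)-8-bromo-2-(4-methoxyphenyl)chroman-7-yl]oxy}-2-(4-methoxyphenyl)acetate (both epimers) | COc1ccc([C@@H]2CCc3c(OCC=C)cc(OC(C(=O)OC)c4ccc(OC)cc4)c(Br)c3O2)cc1 | intermediate
13 | 2-{[(2S)-5-(allyloxy)-8-bromo-2-(4-methoxyphenyl)chroman-7-yl]oxy}-2-(4-methoxyphenyl)acetic acid (both epimers) | COc1ccc([C@@H]2CCc3c(OCC=C)cc(OC(C(=O)O)c4ccc(OC)cc4)c(Br)c3O2)cc1 | intermediate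
14 | lithium 2-{[(2S)-5-(allyloxy)-8-lithio-2-(4-methoxyphenyl)chroman-7-yl]oxy}-2-(4-methoxyphenyl)acetate | COc1ccc([C@@H]2CCc3c(OCC=C)cc(OC(C(=O)[O-])c4ccc(OC)cc4)c([Li])c3O2)cc1.[Li+] | intermediate
15 | (2S)-5-(allyloxy)-2,8-bis(4-methoxyphenyl)-3,4-dihydro-2H-furo[2,3-h]chromen-9(8H)-one (both C-8 epimers) | COc1ccc([C@@H]2CCc3c(OCC=C)cc4OC(c5ccc(OC)cc5)C(=O)c4c3O2)cc1 | intermediate
16 | (2S,8R,9R)-5-(allyloxy)-2,8-bis(4-methoxyphenyl)-3,4,8,9-tetrahydro-2H-furo[2,3-h]chromen-9-ol | COc1ccc([C@@H]2CCc3c(OCC=C)cc4O[C@H](c5ccc(OC)cc5)[C@H](O)c4c3O2)cc1 | intermediate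
17 | 2-hydroxy-4,6-dimethoxybenzaldehyde | COc1cc(O)c(C=O)c(OC)c1 | starting material
18 | 2-(allyloxy)-4,6-dimethoxybenzaldehyde | COc1cc(OCC=C)c(C=O)c(OC)c1 | intermediate
19 | [2-(allyloxy)-4,6-dimethoxyphenyl]methanol | COc1cc(OCC=C)c(CO)c(OC)c1 | intermediate
20 | 2-(allyloxy)-4,6-dimethoxybenzyl methanesulfonate | COc1cc(OCC=C)c(COS(C)(=O)=O)c(OC)c1 | intermediate
21 | 1-(allyloxy)-2-(chloromethyl)-3,5-dimethoxybenzene | COc1cc(OCC=C)c(CCl)c(OC)c1 | intermediate
22 | (2S,8R,9R)-5-(allyloxy)-9-{[2-(allyloxy)-4,6-dimethoxybenzyl]oxy}-2,8-bis(4-methoxyphenyl)-3,4,8,9-tetrahydro-2H-furo[2,3-h]chromene | COc1ccc([C@@H]2CCc3c(OCC=C)cc4O[C@H](c5ccc(OC)cc5)[C@H](OCc5c(OCC=C)cc(OC)cc5OC)c4c3O2)cc1 | intermediate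
23 | (2S,8R,9R)-9-[(2-hydroxy-4,6-dimethoxybenzyl)oxy]-2,8-bis(4-methoxyphenyl)-3,4,8,9-tetrahydro-2H-furo[2,3-h]chromen-5-ol | COc1ccc([C@@H]2CCc3c(O)cc4O[C@H](c5ccc(OC)cc5)[C@H](OCc5c(O)cc(OC)cc5OC)c4c3O2)cc1 | intermediate
24 | (2S,8R,9S,9aS)-tethered dienone (O-9 and C-9a bridged by the 3,5-dimethoxy-1,2-phenylene-methylene unit) | COc1ccc([C@@H]2CCC3=C(O2)[C@]24Oc5cc(OC)cc(OC)c5CO[C@H]2[C@@H](c2ccc(OC)cc2)OC4=CC3=O)cc1 | intermediate
25 | 2-{[(2S,8R,9S,9aS)-9-hydroxy-2,8-bis(4-methoxyphenyl)-5-oxo-3,4,8,9-tetrahydro-2H-furo[2,3-h]chromen-9a(5H)-yl]oxy}-4,6-dimethoxybenzaldehyde | COc1ccc([C@@H]2CCC3=C(O2)[C@]2(Oc4cc(OC)cc(OC)c4C=O)[C@@H](O)[C@@H](c4ccc(OC)cc4)OC2=CC3=O)cc1 | intermediate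
26 | 2-{[(2S,8R,9aS)-2,8-bis(4-methoxyphenyl)-5,9-dioxo-3,4,8,9-tetrahydro-2H-furo[2,3-h]chromen-9a(5H)-yl]oxy}-4,6-dimethoxybenzaldehyde | COc1ccc([C@@H]2CCC3=C(O2)[C@]2(Oc4cc(OC)cc(OC)c4C=O)C(=O)[C@@H](c4ccc(OC)cc4)OC2=CC3=O)cc1 | intermediate
27 | (2S,8S,9aS) epimer of 26 | COc1ccc([C@@H]2CCC3=C(O2)[C@]2(Oc4cc(OC)cc(OC)c4C=O)C(=O)[C@H](c4ccc(OC)cc4)OC2=CC3=O)cc1 | intermediate
28 | CNP0251458.2, (2S,8S,9R,9aS) | COc1ccc([C@@H]2CCC3=C(O2)[C@]24Oc5cc(OC)cc(OC)c5C(=O)[C@@]2(O)[C@H](c2ccc(OC)cc2)OC4=CC3=O)cc1 | target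

**Step count**

Total: 19 steps. Longest linear sequence: 16 steps (steps 1–10 and 14–19); steps 11–13 make the tether reagent 21.

**Steps most likely to fail**

Step 16. The tethered phenol may be oxidised in competition with the chroman phenol, and the two electron-rich benzylic ether bonds may ionise under the oxidising, weakly acidic conditions. The fallback gives up the tether and uses an external phenol that cannot be oxidised. It sets out from ketone 15 and comes back to the route at 27. Ketone 15 is reduced with the enantiomeric catalyst RuCl[(R,R)-TsDPEN](p-cymene) and HCO2Na to the (8S,9S)-alcohol F1. This is silylated (TBSCl, imidazole) to the silyl ether F2 and deallylated (Pd(PPh3)4, morpholine) to the phenol F3. F3 is oxidised with PhI(OAc)2 in the presence of an excess of the hydrogen-bonded, electron-poor phenol 17, which should add to C-9a anti to the silyloxy group and give the aryloxy dienone F4. Cleavage of the silyl ether (HF·pyridine) gives the alcohol F5, and Dess–Martin oxidation gives 27, which enters step 19 directly.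

Step 19. Formation of the Breslow intermediate at the doubly ortho-substituted, electron-rich aldehyde may be slow, so that base-induced loss of the aryloxy group from the C-8 enolate takes over. The fallback forms the same bond by reductive radical coupling. It sets out from 26 (first equilibrated at C-8 with a trace of Et3N to mainly 27) and comes back at the target 28. SmI2 in THF at −78 °C reduces the aryl aldehyde first, and its ketyl adds to the C-9 ketone on the aryloxy face to give the cis-fused diol F6. Oxidation of the secondary benzylic alcohol (MnO2 or Dess–Martin periodinane) then gives 28.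

Step 9. Proton transfer from the acidic α-C–H of the carboxylate to the aryllithium may quench it before it acylates. The fallback builds the ketone first and closes the C–O bond last. It sets out from bromide 9 and comes back at ketone 15. Br/Li exchange (n-BuLi), transmetalation with ZnCl2 and Negishi acylation with 4-methoxyphenylacetyl chloride (Pd(PPh3)4 cat.) give the deoxybenzoin F7. HCl in MeOH gives the phenol F8. CuBr2 brominates the benzylic α-carbon to the bromo ketone F9, which K2CO3 closes to 15.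

**Further compounds**

F1 | step 16 | (2S,8S,9S)-5-(allyloxy)-2,8-bis(4-methoxyphenyl)-3,4,8,9-tetrahydro-2H-furo[2,3-h]chromen-9-ol | COc1ccc([C@@H]2CCc3c(OCC=C)cc4O[C@@H](c5ccc(OC)cc5)[C@@H](O)c4c3O2)cc1
F2 | step 16 | (2S,8S,9S)-5-(allyloxy)-9-(tert-butyldimethylsilyloxy)-2,8-bis(4-methoxyphenyl)-3,4,8,9-tetrahydro-2H-furo[2,3-h]chromene | COc1ccc([C@@H]2CCc3c(OCC=C)cc4O[C@@H](c5ccc(OC)cc5)[C@@H](O[Si](C)(C)C(C)(C)C)c4c3O2)cc1
F3 | step 16 | (2S,8S,9S)-9-(tert-butyldimethylsilyloxy)-2,8-bis(4-methoxyphenyl)-3,4,8,9-tetrahydro-2H-furo[2,3-h]chromen-5-ol | COc1ccc([C@@H]2CCc3c(O)cc4O[C@@H](c5ccc(OC)cc5)[C@@H](O[Si](C)(C)C(C)(C)C)c4c3O2)cc1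
F4 | step 16 | 2-{[(2S,8S,9R,9aS)-9-(tert-butyldimethylsilyloxy)-2,8-bis(4-methoxyphenyl)-5-oxo-3,4,8,9-tetrahydro-2H-furo[2,3-h]chromen-9a(5H)-yl]oxy}-4,6-dimethoxybenzaldehyde | COc1ccc([C@@H]2CCC3=C(O2)[C@]2(Oc4cc(OC)cc(OC)c4C=O)[C@H](O[Si](C)(C)C(C)(C)C)[C@H](c4ccc(OC)cc4)OC2=CC3=O)cc1
F5 | step 16 | 2-{[(2S,8S,9R,9aS)-9-hydroxy-2,8-bis(4-methoxyphenyl)-5-oxo-3,4,8,9-tetrahydro-2H-furo[2,3-h]chromen-9a(5H)-yl]oxy}-4,6-dimethoxybenzaldehyde | COc1ccc([C@@H]2CCC3=C(O2)[C@]2(Oc4cc(OC)cc(OC)c4C=O)[C@H](O)[C@H](c4ccc(OC)cc4)OC2=CC3=O)cc1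
F6 | step 19 | diol corresponding to 28 with the aryl ketone reduced to CH(OH) (either configuration at that carbon) | COc1ccc([C@@H]2CCC3=C(O2)[C@]24Oc5cc(OC)cc(OC)c5C(O)[C@@]2(O)[C@H](c2ccc(OC)cc2)OC4=CC3=O)cc1
F7 | step 9 | 1-[(2S)-5-(allyloxy)-7-(methoxymethoxy)-2-(4-methoxyphenyl)chroman-8-yl]-2-(4-methoxyphenyl)ethanone | COc1ccc([C@@H]2CCc3c(OCC=C)cc(OCOC)c(C(=O)Cc4ccc(OC)cc4)c3O2)cc1
F8 | step 9 | 1-[(2S)-5-(allyloxy)-7-hydroxy-2-(4-methoxyphenyl)chroman-8-yl]-2-(4-methoxyphenyl)ethanone | COc1ccc([C@@H]2CCc3c(OCC=C)cc(O)c(C(=O)Cc4ccc(OC)cc4)c3O2)cc1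
F9 | step 9 | 1-[(2S)-5-(allyloxy)-7-hydroxy-2-(4-methoxyphenyl)chroman-8-yl]-2-bromo-2-(4-methoxyphenyl)ethanone (both epimers) | COc1ccc([C@@H]2CCc3c(OCC=C)cc(O)c(C(=O)C(Br)c4ccc(OC)cc4)c3O2)cc1
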